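**Strategy.** The route rests on disconnecting the C4–C5 bond of the 4-hydroxyfuran-2(5H)-one (tetronic acid) ring. The quaternary C5 is drawn from the C–H bond of an (R)-configured secondary carbinol. Its pyruvate ester is turned into an alkylidene carbene whose divalent carbon (future C4) lies 1,5 to that C5–H through O1–C2–C3. Insertion with retention closes the butenolide and creates the quaternary stereocentre in one operation. The cyclohexane carbons come from meso cis-tetrahydrophthalic anhydride by desymmetrising methylation and iodolactonisation; the bridged lactone later delivers both the hexenoyl ketone and the ring ketone.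

Key step: step 6

Remark: the propenyl-bearing ring carbon is α to the ring ketone and is assumed to be most stable in the target configuration (propenyl equatorial, cis to the furanone-bearing carbon), so it is set last by equilibration.

Step 1
Reactants: 1 cis-1,2,3,6-tetrahydrophthalic anhydride (meso)
Product: 2 (1R,6S)-6-acetylcyclohex-3-ene-1-carboxylic acid
Conditions: Me2Zn, Pd(OAc)2 (cat.), (R)-1-[(S)-2-(diphenylphosphino)ferrocenyl]ethyldicyclohexylphosphine (Josiphos ligand, cat.; enantiomer chosen for the (1R,6S) acid), 4-fluorostyrene (additive), THF, rt; aq. HCl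
Reagents that add atoms: dimethylzinc, C[Zn]C
Why: Pd-catalysed enantioselective desymmetrising acyl cross-coupling of a meso cyclic anhydride with a dialkylzinc, in which the chiral bisphosphine selects one of the two enantiotopic acyl C–O bonds, so the cis pair C1/C6 should emerge as (1R,6S) and the zinc carboxylate formed resists a second alkylation.

Step 2
Reactants: 2 (1R,6S)-6-acetylcyclohex-3-ene-1-carboxylic acid
Product: 3 (1R,2S,4S,5S)-2-acetyl-4-iodo-6-oxabicyclo[3.2.1]octan-7-one
Conditions: I2, KI, NaHCO3, H2O/CH2Cl2, 0 °C to rt, dark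
Reagents that add atoms: iodine, II
Why: Iodolactonisation, in which the carboxylate opens the iodonium ion anti and intramolecularly to form the γ-lactone, so oxygen lands on the future ketone carbon (cis to the carboxyl carbon) and iodine on the future propenyl carbon (trans to oxygen), while the bridged lactone locks the cis relation of the two carbonyl-bearing carbons.

Step 3
Reactants: 3 (1R,2S,4S,5S)-2-acetyl-4-iodo-6-oxabicyclo[3.2.1]octan-7-one; 4 (E)-1-bromoprop-1-ene
Product: 5 (1R,2S,4R,5S)-2-acetyl-4-[(1E)-prop-1-en-1-yl]-6-oxabicyclo[3.2.1]octan-7-one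
Conditions: NiI2 (cat.), 4,4′-di-tert-butyl-2,2′-bipyridine (cat.), Mn powder, NaI (cat.), DMPU, 40 °C
Reagents that add atoms: none
Why: Ni-catalysed reductive cross-electrophile coupling of a secondary alkyl iodide with an alkenyl bromide, in which the C4 radical is captured by the alkenyl–nickel species with retention of the E geometry and is expected to be trapped anti to the adjacent lactone C–O bond, a facial outcome that is inconsequential because this centre is re-set in step 11.

Step 4
Reactants: 5 (1R,2S,4R,5S)-2-acetyl-4-[(1E)-prop-1-en-1-yl]-6-oxabicyclo[3.2.1]octan-7-one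
Product: 6 (1R,2S,4R,5S)-2-[(1R)-1-hydroxyethyl]-4-[(1E)-prop-1-en-1-yl]-6-oxabicyclo[3.2.1]octan-7-one
Conditions: (S)-Me-CBS oxazaborolidine, (S)-1-methyl-3,3-diphenyltetrahydro-1H,3H-pyrrolo[1,2-c][1,3,2]oxazaborole (cat.), catecholborane, toluene, −78 °C; MeOH, then pH 7 buffer
Reagents that add atoms: none
Why: Corey–Bakshi–Shibata reduction under reagent control, in which the (S)-catalyst should deliver hydride to the methyl ketone (large group = bicyclic residue, small group = methyl) to give the (R)-carbinol, and catecholborane at low temperature leaves the alkene and the lactone untouched.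

Step 5
Reactants: 6 (1R,2S,4R,5S)-2-[(1R)-1-hydroxyethyl]-4-[(1E)-prop-1-en-1-yl]-6-oxabicyclo[3.2.1]octan-7-one; 7 pyruvic acid
Product: 8 (1R)-1-[(1R,2S,4R,5S)-7-oxo-4-[(1E)-prop-1-en-1-yl]-6-oxabicyclo[3.2.1]octan-2-yl]ethyl 2-oxopropanoate
Conditions: DCC, DMAP (cat.), CH2Cl2, 0 °C
Reagents that add atoms: none
Why: Steglich esterification acylates the carbinol oxygen without touching its C–H stereocentre and installs O1–C2–C3 (with the C3 methyl) together with the ketone that will become the carbene carbon.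

Step 6
Reactants: 8 (1R)-1-[(1R,2S,4R,5S)-7-oxo-4-[(1E)-prop-1-en-1-yl]-6-oxabicyclo[3.2.1]octan-2-yl]ethyl 2-oxopropanoate
Product: 11 (1R,2S,4R,5S)-2-[(2R)-2,4-dimethyl-5-oxo-2,5-dihydrofuran-2-yl]-4-[(1E)-prop-1-en-1-yl]-6-oxabicyclo[3.2.1]octan-7-one, via diazoalkene 9 (not isolated), via alkylidene carbene 10 (not isolated)
Conditions: TMSCHN2, n-BuLi, THF, −78 °C; add 8; warm to 0 °C
Reagents that add atoms: trimethylsilyldiazomethane, C[Si](C)(C)C=[N+]=[N-]
Why: Lithiated trimethylsilyldiazomethane adds to the ketone carbonyl of the pyruvate and Peterson-type loss of Me3SiOLi gives diazoalkene 9, which expels N2 to the alkylidene carbene 10; its divalent carbon (future C4) inserts into the C5–H bond, forming C4–C5 and leaving the C3=C4 double bond of the butenolide. The closest known reaction type is the Colvin-type generation of alkylidene carbenes from ketones followed by 1,5-C–H insertion at an oxygen-bearing methine, as used for 2,5-dihydrofurans and cyclopentenes. The five-membered lactone O1–C2–C3–C4–C5 closes by this concerted three-centre 1,5-insertion. C5 is not set by a facial choice: front-side insertion replaces H by C4 with retention, so the (R)-carbinol of step 4 becomes the (R)-quaternary centre. The step needs attack of the reagent on the α-keto ester ketone (far more electrophilic than the bridged lactone) and site-selective insertion, which is secured because C5–H is the only C–H 1,5 to the carbene carbon and is an O-activated methine, while 1,2-shift of the methyl group is slow. The s-cis ester rotamer must be reached within the lifetime of 10, which is the main risk.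

Step 7
Reactants: 11 (1R,2S,4R,5S)-2-[(2R)-2,4-dimethyl-5-oxo-2,5-dihydrofuran-2-yl]-4-[(1E)-prop-1-en-1-yl]-6-oxabicyclo[3.2.1]octan-7-one
Product: 13 (1R,2S,4R,5S)-2-[(2R)-3-hydroxy-2,4-dimethyl-5-oxooxolan-2-yl]-4-[(1E)-prop-1-en-1-yl]-6-oxabicyclo[3.2.1]octan-7-one (mixture at the two new oxolane centres), via boronate 12 (not isolated)
Conditions: B2pin2, CuCl (cat.), Xantphos (cat.), NaOtBu (cat.), MeOH, THF, rt; then NaBO3·4H2O, THF/H2O, rt
Reagents that add atoms: bis(pinacolato)diboron, CC1(C)OB(OC1(C)C)B1OC(C)(C)C(C)(C)O1 (boron of 12); sodium perborate, [Na+].[O-]OB=O (oxygen of 13)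
Why: Copper-catalysed conjugate borylation places boron on the β-carbon (C4) of the unsaturated lactone only, the isolated propenyl group being inert, and perborate oxidation converts C–B into C–OH; the two new stereocentres (C3, C4) are destroyed in step 8 and need no control.

Step 8
Reactants: 13 (1R,2S,4R,5S)-2-[(2R)-3-hydroxy-2,4-dimethyl-5-oxooxolan-2-yl]-4-[(1E)-prop-1-en-1-yl]-6-oxabicyclo[3.2.1]octan-7-one
Product: 14 (1R,2S,4R,5S)-2-[(2R)-3-hydroxy-2,4-dimethyl-5-oxo-2,5-dihydrofuran-2-yl]-4-[(1E)-prop-1-en-1-yl]-6-oxabicyclo[3.2.1]octan-7-one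
Conditions: DMP, CH2Cl2, 0 °C to rt
Reagents that add atoms: none
Why: Dess–Martin oxidation of the β-hydroxy lactone gives the β-keto lactone, which enolises fully to the 3-methyltetronic acid, and the quaternary C5 cannot epimerise.

Step 9
Reactants: 15 (3E)-pent-3-en-1-ol
Product: 16 (2E)-5-iodopent-2-ene
Conditions: I2, PPh3, imidazole, CH2Cl2, 0 °C
Reagents that add atoms: iodine, II
Why: Appel-type iodination is an SN2 displacement at the primary carbon that leaves the E-alkene untouched.

Step 10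
Reactants: 14 (1R,2S,4R,5S)-2-[(2R)-3-hydroxy-2,4-dimethyl-5-oxo-2,5-dihydrofuran-2-yl]-4-[(1E)-prop-1-en-1-yl]-6-oxabicyclo[3.2.1]octan-7-one; 16 (2E)-5-iodopent-2-ene
Product: 18 (5R)-5-[(1S,2R,4S,5R)-2-[(4E)-hex-4-enoyl]-4-hydroxy-5-[(1E)-prop-1-en-1-yl]cyclohexyl]-4-hydroxy-3,5-dimethylfuran-2(5H)-one, via pent-3-enyllithium 17 (not isolated)
Conditions: 16 (3 equiv), t-BuLi (6 equiv), Et2O/pentane, −78 °C; then 14 in THF, −78 °C; aq. NH4Cl
Reagents that add atoms: none
Why: Iodine–lithium exchange gives the homoallyllithium, whose first equivalent deprotonates the tetronic acid (the tetronate is inert) and whose second adds once to the bridged lactone carbonyl to give a lithium hemiketal that is stable at −78 °C and collapses on work-up to the hexenoyl ketone and the ring alcohol (in equilibrium with its lactol), without touching any stereocentre.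

Step 11
Reactants: 18 (5R)-5-[(1S,2R,4S,5R)-2-[(4E)-hex-4-enoyl]-4-hydroxy-5-[(1E)-prop-1-en-1-yl]cyclohexyl]-4-hydroxy-3,5-dimethylfuran-2(5H)-one
Product: 20 (5R)-5-[(1S,2R,5S)-2-[(4E)-hex-4-enoyl]-4-oxo-5-[(1E)-prop-1-en-1-yl]cyclohexyl]-4-hydroxy-3,5-dimethylfuran-2(5H)-one (target), via axial-propenyl ketone 19 (not isolated)
Conditions: DMP, CH2Cl2, 0 °C; then DBU, CH2Cl2, 0 °C to rt; dilute aq. citric acid
Reagents that add atoms: none
Why: Dess–Martin oxidation of the ring alcohol gives the ketone, after which base-mediated equilibration of the now acidic α-carbon (kinetic α-protonation of the dienolate keeps the alkene out of conjugation) should move the propenyl group into the equatorial position cis-1,3 to the furanone-bearing carbon, the tetronic acid being protected as its salt.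

**Compound list**

1 | cis-1,2,3,6-tetrahydrophthalic anhydride (meso) | O=C1OC(=O)[C@@H]2CC=CC[C@H]12 | starting material
2 | (1R,6S)-6-acetylcyclohex-3-ene-1-carboxylic acid | OC(=O)[C@@H]1CC=CC[C@@H]1C(C)=O | intermediate
3 | (1R,2S,4S,5S)-2-acetyl-4-iodo-6-oxabicyclo[3.2.1]octan-7-one | O=C1O[C@H]2C[C@@H]1[C@@H](C(C)=O)C[C@@H]2I | intermediate
4 | (E)-1-bromoprop-1-ene | C/C=C/Br | starting material
5 | (1R,2S,4R,5S)-2-acetyl-4-[(1E)-prop-1-en-1-yl]-6-oxabicyclo[3.2.1]octan-7-one | O=C1O[C@H]2C[C@@H]1[C@@H](C(C)=O)C[C@@H]2/C=C/C | intermediate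
6 | (1R,2S,4R,5S)-2-[(1R)-1-hydroxyethyl]-4-[(1E)-prop-1-en-1-yl]-6-oxabicyclo[3.2.1]octan-7-one | O=C1O[C@H]2C[C@@H]1[C@@H]([C@@H](C)O)C[C@@H]2/C=C/C | intermediate
7 | pyruvic acid | CC(=O)C(=O)O | starting material
8 | (1R)-1-[(1R,2S,4R,5S)-7-oxo-4-[(1E)-prop-1-en-1-yl]-6-oxabicyclo[3.2.1]octan-2-yl]ethyl 2-oxopropanoate | O=C1O[C@H]2C[C@@H]1[C@@H]([C@@H](C)OC(=O)C(C)=O)C[C@@H]2/C=C/C | intermediate
9 | diazoalkene: the same ester with the ketone C=O replaced by C=C=N2 (3-diazo-2-methylprop-2-enoate) | O=C1O[C@H]2C[C@@H]1[C@@H]([C@@H](C)OC(=O)C(C)=C=[N+]=[N-])C[C@@H]2/C=C/C | intermediate (not isolated)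
10 | alkylidene carbene: the same ester carrying a divalent terminal carbon (2-methylprop-2-en-3-ylidene ester) | O=C1O[C@H]2C[C@@H]1[C@@H]([C@@H](C)OC(=O)C(C)=[C])C[C@@H]2/C=C/C | intermediate (not isolated)
11 | (1R,2S,4R,5S)-2-[(2R)-2,4-dimethyl-5-oxo-2,5-dihydrofuran-2-yl]-4-[(1E)-prop-1-en-1-yl]-6-oxabicyclo[3.2.1]octan-7-one | O=C1O[C@H]2C[C@@H]1[C@@H]([C@@]3(C)OC(=O)C(C)=C3)C[C@@H]2/C=C/C | intermediate
12 | (1R,2S,4R,5S)-2-[(2S)-2,4-dimethyl-5-oxo-3-(4,4,5,5-tetramethyl-1,3,2-dioxaborolan-2-yl)oxolan-2-yl]-4-[(1E)-prop-1-en-1-yl]-6-oxabicyclo[3.2.1]octan-7-one | O=C1O[C@H]2C[C@@H]1[C@@H]([C@@]3(C)OC(=O)C(C)C3B4OC(C)(C)C(C)(C)O4)C[C@@H]2/C=C/C | intermediate (not isolated)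
13 | (1R,2S,4R,5S)-2-[(2R)-3-hydroxy-2,4-dimethyl-5-oxooxolan-2-yl]-4-[(1E)-prop-1-en-1-yl]-6-oxabicyclo[3.2.1]octan-7-one (mixture at oxolane C3/C4) | O=C1O[C@H]2C[C@@H]1[C@@H]([C@@]3(C)OC(=O)C(C)C3O)C[C@@H]2/C=C/C | intermediate
14 | (1R,2S,4R,5S)-2-[(2R)-3-hydroxy-2,4-dimethyl-5-oxo-2,5-dihydrofuran-2-yl]-4-[(1E)-prop-1-en-1-yl]-6-oxabicyclo[3.2.1]octan-7-one | O=C1O[C@H]2C[C@@H]1[C@@H]([C@@]3(C)OC(=O)C(C)=C3O)C[C@@H]2/C=C/C | intermediate
15 | (3E)-pent-3-en-1-ol | C/C=C/CCO | starting material
16 | (2E)-5-iodopent-2-ene | C/C=C/CCI | intermediate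
17 | [(3E)-pent-3-en-1-yl]lithium | [Li]CC/C=C/C | intermediate (not isolated)
18 | (5R)-5-[(1S,2R,4S,5R)-2-[(4E)-hex-4-enoyl]-4-hydroxy-5-[(1E)-prop-1-en-1-yl]cyclohexyl]-4-hydroxy-3,5-dimethylfuran-2(5H)-one | C/C=C/CCC(=O)[C@@H]1C[C@H](O)[C@@H](/C=C/C)C[C@@H]1[C@@]1(C)OC(=O)C(C)=C1O | intermediate
19 | (5R)-5-[(1S,2R,5R)-2-[(4E)-hex-4-enoyl]-4-oxo-5-[(1E)-prop-1-en-1-yl]cyclohexyl]-4-hydroxy-3,5-dimethylfuran-2(5H)-one (propenyl axial) | C/C=C/CCC(=O)[C@@H]1CC(=O)[C@@H](/C=C/C)C[C@@H]1[C@@]1(C)OC(=O)C(C)=C1O | intermediate (not isolated)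
20 | (5R)-5-[(1S,2R,5S)-2-[(4E)-hex-4-enoyl]-4-oxo-5-[(1E)-prop-1-en-1-yl]cyclohexyl]-4-hydroxy-3,5-dimethylfuran-2(5H)-one | C/C=C/CCC(=O)[C@@H]1CC(=O)[C@H](/C=C/C)C[C@@H]1[C@@]1(C)OC(=O)C(C)=C1O | target

**Step count.** Total: 11 steps. Longest linear sequence: 10 steps (steps 1–8, 10, 11); step 9 is a one-step side branch.

**Steps most likely to fail**

Step 6. The carbene may decay by 1,2-shift to the alk-2-ynoate or by intermolecular reactions before the ester reaches the s-cis rotamer that insertion requires. The fallback sets out from alcohol 6. Rh2(OAc)4-catalysed O–H insertion of 1-diazopropan-2-one would give the acetonyl ether F1. The same diazo-olefination with TMSCHN2/n-BuLi would pass through the diazoalkene F2 and the alkylidene carbene F3, now held by an ether tether with no rotamer bias, to the 2,5-dihydrofuran F4, with the same retention at the quaternary carbon. Allylic oxidation of the ring O–CH2 group (CrO3, 3,5-dimethylpyrazole, CH2Cl2, −20 °C) would return to butenolide 11.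

Step 3. An organometallic intermediate at C4 may undergo reductive β-elimination of the lactone carboxylate, reopening the bicycle to the cyclohexene acid, or the coupling may stall. The fallback sets out from iodolactone 3. A Keck radical allylation (allyltributylstannane, AIBN, benzene, 80 °C), a pure radical chain without a carbon–metal bond at C4, would give the allyl lactone F5. RuHCl(CO)(PPh3)3 in toluene at 80 °C would then move the double bond by one position and return to 5.

Step 10. The hemiketal may collapse early and the liberated ketone may add a second equivalent of the organolithium. The fallback sets out from 14. Me(MeO)NH·HCl with AlMe3 in CH2Cl2 would open the bridged lactone to the hydroxy Weinreb amide F6. Excess (E)-pent-3-enylmagnesium iodide F7 (from 16 and Mg in Et2O) would then stop at the chelated adduct and return, after work-up, to 18.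

Further compounds
F1 | step 6 | 1-{(1R)-1-[(1R,2S,4R,5S)-7-oxo-4-[(1E)-prop-1-en-1-yl]-6-oxabicyclo[3.2.1]octan-2-yl]ethoxy}propan-2-one | O=C1O[C@H]2C[C@@H]1[C@@H]([C@@H](C)OCC(C)=O)C[C@@H]2/C=C/C
F2 | step 6 | diazoalkene from F1 (3-diazo-2-methylprop-2-enyl ether) | O=C1O[C@H]2C[C@@H]1[C@@H]([C@@H](C)OCC(C)=C=[N+]=[N-])C[C@@H]2/C=C/C
F3 | step 6 | alkylidene carbene from F2 | O=C1O[C@H]2C[C@@H]1[C@@H]([C@@H](C)OCC(C)=[C])C[C@@H]2/C=C/C
F4 | step 6 | (1R,2S,4R,5S)-2-[(2R)-2,4-dimethyl-2,5-dihydrofuran-2-yl]-4-[(1E)-prop-1-en-1-yl]-6-oxabicyclo[3.2.1]octan-7-one | O=C1O[C@H]2C[C@@H]1[C@@H]([C@@]3(C)OCC(C)=C3)C[C@@H]2/C=C/C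
F5 | step 3 | (1R,2S,4S,5S)-2-acetyl-4-(prop-2-en-1-yl)-6-oxabicyclo[3.2.1]octan-7-one | O=C1O[C@H]2C[C@@H]1[C@@H](C(C)=O)C[C@@H]2CC=C
F6 | step 10 | (1R,2S,4S,5R)-4-hydroxy-2-[(2R)-3-hydroxy-2,4-dimethyl-5-oxo-2,5-dihydrofuran-2-yl]-N-methoxy-N-methyl-5-[(1E)-prop-1-en-1-yl]cyclohexane-1-carboxamide | CON(C)C(=O)[C@@H]1C[C@H](O)[C@@H](/C=C/C)C[C@@H]1[C@@]1(C)OC(=O)C(C)=C1O
F7 | step 10 | (E)-pent-3-enylmagnesium iodide | I[Mg]CC/C=C/C
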